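**Plan**

Numbering: pyran O1, C2 (bears ring A, the 3,4-dihydroxy-5-methoxyphenyl group), C3, C4 (carbinol), C5, C6 (bears the C7–C8 chain to ring B, the 4-hydroxyphenyl group).
Feature: O1–C2 with ring A is the C=O of an aryl aldehyde in latent form, and C3–C4(O)–C5–C6 is a 2-oxygenated butadiene with the arylethyl chain on its terminus, so the oxygenated pyran maps onto a carbonyl [4+2] adduct.
Retrosynthesis: remove the three benzyl ethers, take C4–OH back to the ketone and its enol silane, cut C2–C3 and O1–C6 (hetero-Diels–Alder), then cut the C5=C6 alkene of the diene (Wittig).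
Forward: the ring A aldehyde (1 step) and the ring B diene (4 steps) are made in parallel and joined in the cycloaddition that closes the only new ring; enol silane hydrolysis, ketone reduction and hydrogenolysis follow.
Stereochemistry: C2 from the chiral Schiff-base complex CrCl(L) of step 6 (Si face of the aldehyde), C6 from the endo transition state on the (E)-diene (2,6-cis), C4 from axial hydride attack on the chair pyranone (all-cis).

Key step: step 6

Assumption: the catalyst is taken to show the same sense of induction as with simple aldehydes, where the CrCl(L) complex from (1R,2S)-aminoindanol sends the diene to the Re face; the (1S,2R) complex is therefore specified for the Si-face attack that gives (2S), and both antipodes of the aminoindanol are commercial.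

**Route**

Step 1
Reactants: 1 3,4-dihydroxy-5-methoxybenzaldehyde
Product: 2 3,4-bis(benzyloxy)-5-methoxybenzaldehyde
Conditions: BnBr (2.4 equiv), K2CO3 (3 equiv), DMF, 60 °C
Reagents that add atoms: benzyl bromide, BrCc1ccccc1
Why: Williamson ether synthesis: both catechol phenoxides are alkylated by the primary benzylic bromide, and the aldehyde is inert to carbonate.

Step 2
Reactants: 3 3-(4-hydroxyphenyl)propanoic acid
Product: 4 benzyl 3-[4-(benzyloxy)phenyl]propanoate
Conditions: BnBr (2.3 equiv), K2CO3 (3 equiv), DMF, 60 °C
Reagents that add atoms: benzyl bromide, BrCc1ccccc1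
Why: Williamson-type O-alkylation of both the phenoxide and the carboxylate should give the benzyl ether benzyl ester in one operation.

Step 3
Reactants: 4 benzyl 3-[4-(benzyloxy)phenyl]propanoate
Product: 6 3-[4-(benzyloxy)phenyl]propanal, via aluminium hemiacetal 5 (not isolated)
Conditions: i-Bu2AlH (1.05 equiv), CH2Cl2, −78 °C; then MeOH, aq. KNaC4H4O6 (potassium sodium tartrate), rt
Reagents that add atoms: none
Why: Partial ester reduction: one hydride adds at −78 °C to give the tetrahedral aluminium hemiacetal 5, which persists in the cold and releases the aldehyde only on aqueous quench, the aryl benzyl ether being untouched.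

Step 4
Reactants: 6 3-[4-(benzyloxy)phenyl]propanal; 7 1-(triphenylphosphoranylidene)propan-2-one
Product: 8 (3E)-6-[4-(benzyloxy)phenyl]hex-3-en-2-one
Conditions: toluene, 80 °C
Reagents that add atoms: none
Why: Wittig reaction of a stabilised acyl ylide with an unhindered aliphatic aldehyde, which under thermodynamic control should give the (E)-enone.

Step 5
Reactants: 8 (3E)-6-[4-(benzyloxy)phenyl]hex-3-en-2-one
Product: 9 (3E)-6-[4-(benzyloxy)phenyl]-2-(triethylsilyloxy)hexa-1,3-diene
Conditions: Et3SiOTf (1.2 equiv), Et3N (2 equiv), Et2O, −78 to 0 °C; cold aq. NaHCO3 work-up, used without chromatography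
Reagents that add atoms: triethylsilyl trifluoromethanesulfonate, CC[Si](CC)(CC)OS(=O)(=O)C(F)(F)F
Why: Soft enolisation with O-silylation of a methyl ketone: the silyl triflate activates the carbonyl and Et3N removes the more accessible methyl proton in preference to the γ-proton, giving the cross-conjugated 2-silyloxy diene with the E-alkene intact.

Step 6
Reactants: 2 3,4-bis(benzyloxy)-5-methoxybenzaldehyde; 9 (3E)-6-[4-(benzyloxy)phenyl]-2-(triethylsilyloxy)hexa-1,3-diene
Product: 10 (2S,6S)-2-[3,4-bis(benzyloxy)-5-methoxyphenyl]-6-[2-(4-benzyloxyphenyl)ethyl]-4-(triethylsilyloxy)-3,6-dihydro-2H-pyran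
Conditions: 9 (1.3 equiv), CrCl(L) (5 mol%, trivalent chromium; L = C27H29NO2, the dianion of the Schiff base from (1S,2R)-cis-1-amino-2-indanol and 3-(1-adamantyl)-2-hydroxy-5-methylbenzaldehyde), powdered 4 Å MS, acetone, rt; filtration through Et3N-treated silica
Reagents that add atoms: none
Why: The chromium centre (trivalent chromium) binds the carbonyl oxygen of 2 anti to ring A and covers the Re face, so that the CH2 terminus of 9, made nucleophilic by the 2-silyloxy group, bonds to the carbonyl carbon (C2–C3) while the carbonyl oxygen bonds to the substituted diene terminus (O1–C6) in a concerted, asynchronous hetero-Diels–Alder cycloaddition. The closest known reaction type is the enantioselective [4+2] addition of aldehydes, benzaldehyde included, to 1-substituted 3-silyloxybutadienes under tridentate Schiff-base complexes of the CrCl(L) type. The dihydropyran ring closes by intermolecular [4+2] cycloaddition, both of its new bonds arising in one transition state, so no separate ring-closure mode competes. C2 is set by the catalyst through attack on the Si face of the aldehyde (2S), and C6 is set relative to C2 by the endo transition state acting on the E-configured C5=C6 bond, which places ring A and the arylethyl chain cis (6S). The step needs enantioface selection, endo selectivity and one regiochemistry; the catalyst supplies the first, the E-alkene together with the endo preference of the aryl group the second, and the polarisation by the silyloxy group on C4 the third. The 4-benzyloxy group of 2 is flanked on both sides and twisted out of conjugation while the two meta oxygens withdraw inductively, so the aldehyde should stay electrophilic enough for this mono-oxygenated diene.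

Step 7
Reactants: 10 (2S,6S)-2-[3,4-bis(benzyloxy)-5-methoxyphenyl]-6-[2-(4-benzyloxyphenyl)ethyl]-4-(triethylsilyloxy)-3,6-dihydro-2H-pyran
Product: 11 (2S,6S)-2-[3,4-bis(benzyloxy)-5-methoxyphenyl]-6-[2-(4-benzyloxyphenyl)ethyl]oxan-4-one
Conditions: 1 M aq. HCl (cat.), THF, 0 °C
Reagents that add atoms: none
Why: Acid-catalysed hydrolysis of a silyl enol ether: protonation at C5 and transfer of the silyl group to water unmask the C4 ketone without touching C2 or C6, and the short cold exposure should avoid β-alkoxy elimination.

Step 8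
Reactants: 11 (2S,6S)-2-[3,4-bis(benzyloxy)-5-methoxyphenyl]-6-[2-(4-benzyloxyphenyl)ethyl]oxan-4-one
Product: 12 (2S,4R,6S)-2-[3,4-bis(benzyloxy)-5-methoxyphenyl]-6-[2-(4-benzyloxyphenyl)ethyl]oxan-4-ol
Conditions: NaBH4, MeOH, −40 to 0 °C
Reagents that add atoms: none
Why: Borohydride reduction of a conformationally locked cyclic ketone: with the C2 and C6 substituents both equatorial in the chair, the small hydride should attack C4 along the axial trajectory and leave the hydroxyl equatorial, cis to both substituents (4R).

Step 9
Reactants: 12 (2S,4R,6S)-2-[3,4-bis(benzyloxy)-5-methoxyphenyl]-6-[2-(4-benzyloxyphenyl)ethyl]oxan-4-ol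
Product: 13 (2S,4R,6S)-2-(3,4-dihydroxy-5-methoxyphenyl)-6-[2-(4-hydroxyphenyl)ethyl]oxan-4-ol
Conditions: H2 (1 atm), 10% Pd/C, EtOAc–MeOH, rt, stopped when the last benzyl ether is consumed; work-up under argon
Reagents that add atoms: none
Why: Catalytic hydrogenolysis of the three primary benzyl aryl ethers, which should be cleaved far faster than the secondary, ring-bound benzylic C2–O1 bond, so the pyran and its three stereocentres should survive.

**Compound list**

1 | 3,4-dihydroxy-5-methoxybenzaldehyde | COc1cc(C=O)cc(O)c1O | starting material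
2 | 3,4-bis(benzyloxy)-5-methoxybenzaldehyde | COc1cc(C=O)cc(OCc2ccccc2)c1OCc1ccccc1 | intermediate
3 | 3-(4-hydroxyphenyl)propanoic acid | OC(=O)CCc1ccc(O)cc1 | starting material
4 | benzyl 3-[4-(benzyloxy)phenyl]propanoate | O=C(CCc1ccc(OCc2ccccc2)cc1)OCc1ccccc1 | intermediate
5 | [1-(benzyloxy)-3-(4-benzyloxyphenyl)propoxy]bis(2-methylpropyl)aluminium (aluminium hemiacetal, racemic at the acetal carbon, formed in the flask) | CC(C)C[Al](CC(C)C)OC(CCc1ccc(OCc2ccccc2)cc1)OCc1ccccc1 | intermediate
6 | 3-[4-(benzyloxy)phenyl]propanal | O=CCCc1ccc(OCc2ccccc2)cc1 | intermediate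
7 | 1-(triphenylphosphoranylidene)propan-2-one | CC(=O)C=P(c1ccccc1)(c1ccccc1)c1ccccc1 | starting material
8 | (3E)-6-[4-(benzyloxy)phenyl]hex-3-en-2-one | CC(=O)/C=C/CCc1ccc(OCc2ccccc2)cc1 | intermediate
9 | (3E)-6-[4-(benzyloxy)phenyl]-2-(triethylsilyloxy)hexa-1,3-diene | C=C(O[Si](CC)(CC)CC)/C=C/CCc1ccc(OCc2ccccc2)cc1 | intermediate
10 | (2S,6S)-2-[3,4-bis(benzyloxy)-5-methoxyphenyl]-6-[2-(4-benzyloxyphenyl)ethyl]-4-(triethylsilyloxy)-3,6-dihydro-2H-pyran | COc1cc([C@@H]2CC(O[Si](CC)(CC)CC)=C[C@H](CCc3ccc(OCc4ccccc4)cc3)O2)cc(OCc2ccccc2)c1OCc1ccccc1 | intermediate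
11 | (2S,6S)-2-[3,4-bis(benzyloxy)-5-methoxyphenyl]-6-[2-(4-benzyloxyphenyl)ethyl]oxan-4-one | COc1cc([C@@H]2CC(=O)C[C@H](CCc3ccc(OCc4ccccc4)cc3)O2)cc(OCc2ccccc2)c1OCc1ccccc1 | intermediate
12 | (2S,4R,6S)-2-[3,4-bis(benzyloxy)-5-methoxyphenyl]-6-[2-(4-benzyloxyphenyl)ethyl]oxan-4-ol | COc1cc([C@@H]2C[C@H](O)C[C@H](CCc3ccc(OCc4ccccc4)cc3)O2)cc(OCc2ccccc2)c1OCc1ccccc1 | intermediate
13 | (2S,4R,6S)-2-(3,4-dihydroxy-5-methoxyphenyl)-6-[2-(4-hydroxyphenyl)ethyl]oxan-4-ol | COc1cc([C@@H]2C[C@H](O)C[C@H](CCc3ccc(O)cc3)O2)cc(O)c1O | target

Total step count: 9. Longest linear sequence: 8 steps (steps 2 to 9, from 3 to 13).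

**Steps most likely to fail**

Step 6. The cycloaddition may be slow with this oxygen-rich aryl aldehyde, so that hydrolysis of the diene or a poorly selective background addition lowers conversion and enantiomeric purity. The fallback sets out from 6 and 2 and comes back at 12, replacing the cycloaddition by a Prins ring closure. Aldehyde 6 would be allylated with allyltributylstannane under catalysis by (R)-BINOL/Ti(OiPr)4 (tetravalent titanium). Addition to the Re face is expected, giving (3S)-1-[4-(benzyloxy)phenyl]hex-5-en-3-ol F1, which fixes C6. Prins cyclisation of F1 with aldehyde 2 in CF3CO2H/CH2Cl2 would form O1–C2 and C2–C3 through a chair oxocarbenium ion with ring A and the chain equatorial, and trifluoroacetate would be captured equatorially at C4. This should give (2S,4R,6S)-2-[3,4-bis(benzyloxy)-5-methoxyphenyl]-6-[2-(4-benzyloxyphenyl)ethyl]oxan-4-yl trifluoroacetate F2. Methanolysis of F2 with K2CO3 in MeOH would then free alcohol 12. The homoallylic alcohol is placed on the aliphatic side so that no benzylic carbinol is exposed to ionisation or oxonia-Cope scrambling.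

Step 9. Over-reduction may occur: hydrogenolysis of the benzylic C2–O1 bond would open the pyran while the benzyl ethers are being removed. The fallback sets out from 12 and comes back at 13, exchanging the reductive cleavage for a Lewis-acid dealkylation. BCl3 with pentamethylbenzene as benzyl-cation scavenger in CH2Cl2 at −78 °C, followed by a MeOH quench, should cleave the three aryl benzyl ethers without any hydrogen source that could reduce the ring ether. No new compound arises on this path, which is entered as F0.

Step 8. Hydride delivery to C4 may show insufficient facial selectivity, leaving the axial epimer in the product. The fallback sets out from 11 and comes back at 12 by reversing the selectivity and then inverting. LiBH(s-Bu)3 in THF at −78 °C should attack equatorially and give the axial alcohol (2S,4S,6S)-2-[3,4-bis(benzyloxy)-5-methoxyphenyl]-6-[2-(4-benzyloxyphenyl)ethyl]oxan-4-ol F3. A Mitsunobu reaction of F3 with 4-nitrobenzoic acid, PPh3 and DIAD would invert C4 to give (2S,4R,6S)-2-[3,4-bis(benzyloxy)-5-methoxyphenyl]-6-[2-(4-benzyloxyphenyl)ethyl]oxan-4-yl 4-nitrobenzoate F4. K2CO3 in MeOH would then cleave the ester of F4 and release 12.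

**Further compounds**

F1 | step 6 | (3S)-1-[4-(benzyloxy)phenyl]hex-5-en-3-ol | C=CC[C@@H](O)CCc1ccc(OCc2ccccc2)cc1
F2 | step 6 | (2S,4R,6S)-2-[3,4-bis(benzyloxy)-5-methoxyphenyl]-6-[2-(4-benzyloxyphenyl)ethyl]oxan-4-yl trifluoroacetate | COc1cc([C@@H]2C[C@H](OC(=O)C(F)(F)F)C[C@H](CCc3ccc(OCc4ccccc4)cc3)O2)cc(OCc2ccccc2)c1OCc1ccccc1
F0 | step 9 | none | none
F3 | step 8 | (2S,4S,6S)-2-[3,4-bis(benzyloxy)-5-methoxyphenyl]-6-[2-(4-benzyloxyphenyl)ethyl]oxan-4-ol | COc1cc([C@@H]2C[C@@H](O)C[C@H](CCc3ccc(OCc4ccccc4)cc3)O2)cc(OCc2ccccc2)c1OCc1ccccc1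
F4 | step 8 | (2S,4R,6S)-2-[3,4-bis(benzyloxy)-5-methoxyphenyl]-6-[2-(4-benzyloxyphenyl)ethyl]oxan-4-yl 4-nitrobenzoate | COc1cc([C@@H]2C[C@H](OC(=O)c3ccc(cc3)[N+](=O)[O-])C[C@H](CCc3ccc(OCc4ccccc4)cc3)O2)cc(OCc2ccccc2)c1OCc1ccccc1
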